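**Retrosynthetic overview** (target numbered as a 2,3-dihydro-1-benzofuran: O1, C2, C3, C3a, C4–C7, C7a; ring A = carbocycle, ring B = dihydrofuran)

1. Ring B (O1–C2–C3–C3a–C7a) is cut at C3–C3a and at O1–C7a: a formal (3+2) annulation, with loss of water, of a C–C–O unit onto the C3a–C7a edge of ring A.
2. The three-atom partner is the terminal oxirane that (2R,3R)-2,3-epoxygeraniol releases in the flask by Payne rearrangement; the two-atom partner is isobutyrylfilicinic acid, so the target arises directly from two small fragments.
3. Enabling feature: ring A has a single C–H carbon (future C3a, nucleophilic) between two carbonyl carbons; C7a is flanked only by sp2 carbons and is β to three C=O groups, whereas C4 is shielded by the gem-dimethyl carbon C5.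
4. Ring A comes from phloroglucinol by acylation and dearomative gem-dimethylation; both stereocentres come from the Sharpless epoxidation of geraniol, the one at C2 being inverted once in the Payne event.
5. Ring order: ring A first (arene, then dearomatised), ring B last.

Key step: step 4

Remark: 4, 8 and 9 are enolised β-triketones whose tautomers interconvert freely; each is written in one form, 9 in the chelated exocyclic enol form of the target.

**Step 1**
Reactants: 1 phloroglucinol (benzene-1,3,5-triol); 2 isobutyryl chloride (2-methylpropanoyl chloride)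
Product: 3 2-methyl-1-(2,4,6-trihydroxyphenyl)propan-1-one
Conditions: AlCl3 (3.5 equiv), PhNO2, 0 to 65 °C; aq. HCl
Reagents that add atoms: none
Why: Friedel–Crafts acylation of the threefold-symmetric, highly activated arene can give only one regioisomer, and the chelated aryl ketone formed is deactivated toward a second acylation.

**Step 2**
Reactants: 3 2-methyl-1-(2,4,6-trihydroxyphenyl)propan-1-one
Product: 4 isobutyrylfilicinic acid (3,5-dihydroxy-4,4-dimethyl-2-(2-methylpropanoyl)cyclohexa-2,5-dien-1-one)
Conditions: NaOMe (4 equiv), MeI (2.5 equiv), MeOH, 0 °C to rt; aq. HCl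
Reagents that add atoms: iodomethane, CI
Why: Dearomative double C-methylation of the phloroglucinolate, the standard entry to acylfilicinic acids, in which the second methyl enters at the already methylated carbon and the resulting strongly acidic dienone persists as a delocalised, less nucleophilic anion.

**Step 3**
Reactants: 5 geraniol ((2E)-3,7-dimethylocta-2,6-dien-1-ol)
Product: 6 (2R,3R)-2,3-epoxygeraniol ([(2R,3R)-3-methyl-3-(4-methylpent-3-en-1-yl)oxiran-2-yl]methanol)
Conditions: Ti(OiPr)4 (5 mol %), D-(−)-diethyl tartrate (6 mol %), t-BuOOH, 4 Å MS, CH2Cl2, −20 °C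
Reagents that add atoms: tert-butyl hydroperoxide, CC(C)(C)OO
Why: Sharpless asymmetric epoxidation, in which the allylic hydroxyl binds the Ti(OiPr)4/tartrate catalyst so that only the 2,3-alkene reacts and the D-(−)-tartrate directs oxygen to the face that sets both stereocentres as 2R,3R.

**Step 4**
Reactants: 4 isobutyrylfilicinic acid; 6 (2R,3R)-2,3-epoxygeraniol
Product: 9 (2S,7Z)-7-(1-hydroxy-2-methylpropylidene)-2-[(2R)-2-hydroxy-6-methylhept-5-en-2-yl]-5,5-dimethyl-2,3-dihydro-1-benzofuran-4,6(5H,7H)-dione (the target), via terminal oxirane 7 (not isolated), via C-alkylated diol 8 (not isolated)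
Conditions: 4 (1.5 equiv), NaOH (3.2 equiv), H2O/t-BuOH 1:1, 65 °C, slow addition of 6; then 2 M HCl to pH 1, THF, 45 °C, same flask
Reagents that add atoms: none
Why: Proposed new method: the alkoxide of 6 equilibrates by Payne rearrangement (3-exo-tet, clean inversion at C2) with the terminal oxirane 7, whose unsubstituted carbon is opened in an SN2 step by the single C–H carbon of the dianion of 4 to give 8, and on acidification the secondary hydroxyl of 8 adds 5-exo-trig to the adjacent ring carbonyl and the hemiketal loses water, so that the C–C–O unit of the oxirane is annulated onto the enolised dione edge of ring A in a formal (3+2) process that closes ring B. The closest known reaction types are the Payne rearrangement–opening of 2,3-epoxy alcohols by thiolate or hydroxide in aqueous base, the alkylation of β-dicarbonyl anions by epoxides in aqueous base (acetoacetate and ethylene oxide) and the acid-catalysed cyclodehydration of 2-(2-hydroxyalkyl)-1,3-diones to fused 2,3-dihydrofurans, but their combination with a cyclic triketone as the carbon nucleophile has not been shown. No stereocentre is created, because C2 of ring B keeps the oxygen it received with inversion in the Payne event and the carbinol carbon is never touched, so both configurations descend from the epoxide of step 3. The first selectivity needed is C- over O-alkylation and attack by the carbanion before hydrolysis, which the hydrogen-bonding aqueous medium, the soft primary oxirane carbon and the buffering of free hydroxide by the acidic triketone (present as dianion in excess) should secure. The second is closure onto the carbonyl carbon next to the acyl-bearing carbon, which is β to three carbonyl groups and flanked only by planar sp2 carbons, and not onto the neopentyl-like carbonyl carbon shielded on both faces by the gem-dimethyl group, a bias with precedent in the enol-ether formation of 4,4-dimethylcyclohexane-1,3-dione at its unhindered carbonyl. Five-membered closure by the secondary hydroxyl should outrun six-membered closure by the hindered tertiary hydroxyl.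

**Compound list**

1 | phloroglucinol (benzene-1,3,5-triol) | Oc1cc(O)cc(O)c1 | starting material
2 | isobutyryl chloride (2-methylpropanoyl chloride) | CC(C)C(Cl)=O | starting material
3 | 2-methyl-1-(2,4,6-trihydroxyphenyl)propan-1-one | CC(C)C(=O)c1c(O)cc(O)cc1O | intermediate
4 | isobutyrylfilicinic acid (3,5-dihydroxy-4,4-dimethyl-2-(2-methylpropanoyl)cyclohexa-2,5-dien-1-one) | CC(C)C(=O)C1=C(O)C(C)(C)C(O)=CC1=O | intermediate
5 | geraniol ((2E)-3,7-dimethylocta-2,6-dien-1-ol) | CC(C)=CCC/C(C)=C/CO | starting material
6 | (2R,3R)-2,3-epoxygeraniol ([(2R,3R)-3-methyl-3-(4-methylpent-3-en-1-yl)oxiran-2-yl]methanol) | CC(C)=CCC[C@@]1(C)O[C@@H]1CO | intermediate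
7 | (2R)-6-methyl-2-[(2S)-oxiran-2-yl]hept-5-en-2-ol (Payne isomer of 6, present as its alkoxide) | CC(C)=CCC[C@@](C)(O)[C@@H]1CO1 | intermediate
8 | 6-[(2S,3R)-2,3-dihydroxy-3,7-dimethyloct-6-en-1-yl]-3,5-dihydroxy-4,4-dimethyl-2-(2-methylpropanoyl)cyclohexa-2,5-dien-1-one | CC(C)=CCC[C@@](C)(O)[C@@H](O)CC1=C(O)C(C)(C)C(O)=C(C(=O)C(C)C)C1=O | intermediate
9 | (2S,7Z)-7-(1-hydroxy-2-methylpropylidene)-2-[(2R)-2-hydroxy-6-methylhept-5-en-2-yl]-5,5-dimethyl-2,3-dihydro-1-benzofuran-4,6(5H,7H)-dione | CC(C)=CCC[C@@](C)(O)[C@@H]1CC2=C(O1)/C(=C(/O)C(C)C)C(=O)C(C)(C)C2=O | target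

**Step count**

Total steps: 4. Longest linear sequence: 3 steps (1 → 3 → 4 → 9); the second branch (5 → 6) joins in step 4.

**Steps most likely to fail**

1. Step 4 (Proposed new method). The stabilised dianion may be alkylated on oxygen instead of carbon, or hydroxide may consume the transient oxirane before the carbanion attacks. In the acid stage the hydroxyl may close onto the hindered carbonyl, or the tertiary hydroxyl may close a six-membered ring. The fallback uses known chemistry, sets out from 6 and comes back at 8. Payne rearrangement–opening of 6 by hydroxide (NaOH, H2O/t-BuOH, 70 °C) would give (2S,3R)-3,7-dimethyloct-6-ene-1,2,3-triol F1. Exhaustive silylation (triethylsilyl trifluoromethanesulfonate, 2,6-lutidine, CH2Cl2, 0 °C) would give (2S,3R)-3,7-dimethyl-1,2,3-tris(triethylsilyloxy)oct-6-ene F2. Swern oxidation (oxalyl chloride, DMSO, CH2Cl2, −78 °C, then Et3N, to −30 °C) cleaves and oxidises only the primary silyl ether and should give (2R,3R)-3,7-dimethyl-2,3-bis(triethylsilyloxy)oct-6-enal F3. Three-component reductive alkylation of 4 with F3 (diethyl 2,6-dimethyl-1,4-dihydropyridine-3,5-dicarboxylate, L-proline as catalyst, CH2Cl2, rt; Knoevenagel condensation followed by transfer hydrogenation) forms the C–C bond without any O-alkylation channel. It would give 6-[(2S,3R)-3,7-dimethyl-2,3-bis(triethylsilyloxy)oct-6-en-1-yl]-3,5-dihydroxy-4,4-dimethyl-2-(2-methylpropanoyl)cyclohexa-2,5-dien-1-one F4. Treatment with 1 M HCl in THF (rt to 45 °C) would remove both silyl groups to give 8, which cyclodehydrates to 9 in the same acidic medium as in step 4.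

2. Step 2. Methylation of the polyanion is statistical: mono-, tri- and tetramethylation and some O-methylation can erode the amount of the gem-dimethyl compound and complicate its separation. The fallback builds ring A with the gem-dimethyl carbon already in place; it sets out from 2 and comes back at 4. C-acylation of the enolate of acetone (generated with LiN(SiMe3)2, THF, −78 °C) with 2 would give 5-methylhexane-2,4-dione F5. Its dianion (LiN(iPr)2, THF, −78 to 0 °C) would be acylated at the terminal methyl carbon by dimethyl 2,2-dimethylmalonate to give methyl 2,2,8-trimethyl-3,5,7-trioxononanoate F6. NaOMe in MeOH would then close the six-membered ring by intramolecular Claisen condensation of the doubly activated methylene carbon onto the ester, giving 4.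

3. Step 1. Competing O-acylation and a second C-acylation of the very electron-rich ring, together with strong binding of the product to AlCl3, may lower conversion to the mono-ketone. The fallback is a Hoesch reaction; it sets out from 1 and comes back at 3. Phloroglucinol 1 with isobutyronitrile, ZnCl2 (catalytic) and HCl gas in Et2O at 0 °C would precipitate 2-methyl-1-(2,4,6-trihydroxyphenyl)propan-1-iminium chloride F7, which cannot react a second time. Hydrolysis in hot water would give 3.

**Further compounds**

F1 | step 4 | (2S,3R)-3,7-dimethyloct-6-ene-1,2,3-triol | CC(C)=CCC[C@@](C)(O)[C@@H](O)CO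
F2 | step 4 | (2S,3R)-3,7-dimethyl-1,2,3-tris(triethylsilyloxy)oct-6-ene | CC(C)=CCC[C@@](C)(O[Si](CC)(CC)CC)[C@@H](O[Si](CC)(CC)CC)CO[Si](CC)(CC)CC
F3 | step 4 | (2R,3R)-3,7-dimethyl-2,3-bis(triethylsilyloxy)oct-6-enal | CC(C)=CCC[C@@](C)(O[Si](CC)(CC)CC)[C@@H](O[Si](CC)(CC)CC)C=O
F4 | step 4 | 6-[(2S,3R)-3,7-dimethyl-2,3-bis(triethylsilyloxy)oct-6-en-1-yl]-3,5-dihydroxy-4,4-dimethyl-2-(2-methylpropanoyl)cyclohexa-2,5-dien-1-one | CC(C)=CCC[C@@](C)(O[Si](CC)(CC)CC)[C@@H](O[Si](CC)(CC)CC)CC1=C(O)C(C)(C)C(O)=C(C(=O)C(C)C)C1=O
F5 | step 2 | 5-methylhexane-2,4-dione | CC(C)C(=O)CC(C)=O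
F6 | step 2 | methyl 2,2,8-trimethyl-3,5,7-trioxononanoate | COC(=O)C(C)(C)C(=O)CC(=O)CC(=O)C(C)C
F7 | step 1 | 2-methyl-1-(2,4,6-trihydroxyphenyl)propan-1-iminium chloride | CC(C)C(=[NH2+])c1c(O)cc(O)cc1O.[Cl-]
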